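## The problem

The target 36 is a (2R,3R)-trans-flavanonol: ring A (C4a, C5, C6, C7, C8, C8a) is fused through C4a–C8a to the pyranone ring C, and the 2′,4′-dihydroxyphenyl ring B sits on C2. Ring A is hexasubstituted: oxygens on C5, C7 and C8a (O1), a 3-hydroxy-3-methylbutyl chain on C6, an (R)-lavandulyl group on C8 and the C4 carbonyl on C4a. O1 and O5 both flank C4a, so closing ring C through the wrong one gives the 6-lavandulyl-8-alkyl isomer; the two oxygens must be told apart before ring C exists. There are three stereocentres. The lavandulyl methine is too remote to steer ring C and has to be brought in enantiopure. C3 must be set by a reagent. C2 can be left to thermodynamics, because the O1–C2 bond next to the electron-rich ring B ionises reversibly and the 2,3-trans isomer is favoured. The lavandulyl 1,5-diene and the tertiary carbinol are captured by the neighbouring phenols (chroman formation) under strong Brønsted or Lewis acid, and the diene does not tolerate electrophilic oxidants. The free flavanonol is opened, epimerised or dehydrogenated by base. The enabling feature is that ring A alternates oxygen-bearing carbons (C5, C7, C8a) with carbon- or hydrogen-bearing ones (C6, C8, C4a). C4a–C5–C6–C7 with O5, O7 and the C6 chain is therefore a vinylketene, and C8–C8a with the lavandulyl group and O1 is an oxygen-substituted alkyne.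

## Retrosynthesis

36 ⇒ 35. The last cut is the O5–CH3 bond. O5 has to stay masked until ring C is closed, and a peri methyl ether is the one ether that magnesium iodide removes by chelation and SN2 without strong acid. The commercially obvious O5 ethyl group was rejected: SN2 at ethyl is too slow, and boron halides would ionise the tertiary carbinol and attack the diene. The forward reaction must demethylate beside free phenols, the diene and two carbinols.

35 ⇒ 34. The O1–C2 bond is cut, together with the four MOM ethers and the silyl ether. The precursor is the (αR,βS) chalcone epoxide 34. The alternatives were an oxa-Michael closure followed by C3 hydroxylation (the C3 enolate expels O1) and a dihydroxylation route (OsO4 would attack the lavandulyl alkenes). In 34 only the Cα configuration has to be controlled; Cβ becomes a benzylic cation, and C2 settles trans. The forward reaction must open the epoxide at the benzylic carbon (6-endo) and not by aroyl migration.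

34 ⇒ 33 ⇒ 28 + 31. Removing the epoxide oxygen gives chalcone 33, which is cut at C4–C4a into arene 28 and the ring B cinnamoyl Weinreb amide 31. C4a–H is the only ring hydrogen of 28 and lies between OMe and OMOM, so directed lithiation replaces a Friedel–Crafts acylation that the diene would not survive. The epoxidation must be nucleophilic, which is why it is done on the enone. 31 goes back in two steps to aldehyde 29 via 30.

28 ⇒ 26. This is a protecting-group exchange: the silyl group on O1 and the free O7 hydroxyl of 26 both become MOM ethers. The bulky silyl ether neither directs ortho-lithiation nor survives basic peroxide. MOM does both and is later lost in the ring-closing acid step.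

26 ⇒ 21 + 9 (key). Ring A is cut at C6–C7, C7–C8 and C4a–C8a into cyclobutenone 21 and siloxyalkyne 9. Stepwise C-alkylation of a phloroglucinol core would have to place two different alkyl groups and differentiate three oxygens by statistics or blocking groups. The benzannulation delivers O7 free, O1 silylated and O5 methylated in one neutral step, and the polarity of the alkyne fixes lavandulyl next to O1. The forward reaction needs 21 to open below the temperature at which the 1,5-diene rearranges.

9 ⇒ 6 ⇒ 5 ⇒ 4 ⇒ 2 ⇒ 1. The ynol ether is cut at C≡C to ester 6 (Kowalski homologation). The trisubstituted alkene of 6 is cut to aldehyde 5 (Wittig). Ester 5 comes from aldehyde acid 4, and 4 arises from (R)-carvone 1 by excising C2 and its methyl group through epoxide 2. A p-menthadiene without the ring carbonyl was rejected: it would leave a methyl ketone on the longer arm, and the prenyl alkene would have to come from a tertiary-alcohol dehydration of uncertain regiochemistry. With 1 the two arms differ in oxidation level (acid and aldehyde) and the alkene is built regiospecifically. The stereocentre of 1 maps directly onto the lavandulyl centre.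

21 ⇒ 15 + 18, then 15 ⇒ 13 ⇒ 11 ⇒ 10 and 18 ⇒ 16. The cyclobutenone is cut across C1–C2 and C3–C4 into the ketene of acid 15 and methoxyacetylene 18. Acid 15 comes in three steps from alkenol 10 (silylation, hydroboration, oxidation). Ynol ether 18 is made in one step from chloroacetal 16.

## Roads not taken

Alternative 1: The cut is C4–C4a, made last. Bromine–lithium exchange on the open-chain aryl bromide A1 and attack of the aryllithium on its Weinreb amide would close ring C to the protected flavanonol A2. Merits: both ring C stereocentres are set on an acyclic ring B fragment before the diene is present; the closure is basic and cryogenic; all ring A oxygens can carry the same acetal, so no O5-specific dealkylation is needed. In that last respect this road is better than the chosen plan. Weak points: it does not make ring A, since A1 still needs a pentasubstituted ring A with only O1 free, plus a bromine on C4a. The O1–C2 ether of A1 must be formed intermolecularly at an electron-rich secondary benzylic carbon with a di-ortho-substituted phenol, where ionisation and elimination compete. The aryllithium is generated beside an amide with an α-hydrogen and a β-aryloxy leaving group, so enolisation and β-elimination compete with acylation. Against the cleaner endgame the chosen plan sets a one-step, regiochemically fixed ring A and a ring closure in which C2 corrects itself.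

Alternative 2: The cuts are C3–C4 and O1–C2. A chiral phosphoric acid (BINOL-derived hydrogen phosphate) would dehydrate the ring A salicyl alcohol A3 to its ortho-quinone methide, which adds the (E)-enol pivalate A4 to give the trans-flavan-3-yl pivalate A5. Merits: ring C and both stereocentres in one catalytic step; no epoxide; convergent. In stereochemical economy it is better than the chosen plan. Weak points: A5 is a flavan, so C4 must afterwards be oxidised to the ketone in the presence of two other benzylic methylenes, the allylic positions of the lavandulyl group and the doubly activated C2–H. The acid catalyst also meets the diene and the tertiary silyl ether, and ring A again has to be made first. The chosen plan carries C4 at the ketone level from the acylation onward, which outweighs the extra stereochemical step.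

Alternative 3: The cuts are C4a–C5 and C8–C8a, with ring A built last. The bis(trimethylsilyloxy)diene A7 would add across the bromodihydropyranone A6; loss of HBr and methanol would aromatise to A8. Merits: the ring C stereocentres are made on a small enantiopure pyranone, and O5 and O7 arrive free, so no ether cleavage is needed. In protecting-group economy at ring A it is better than the chosen plan. Weak points: the orientation of the two diene termini toward C4a and C8a rests on a steric and electronic bias, and the reversed mode gives the 6-lavandulyl-8-alkyl isomer. A7 must be generated with defined regiochemistry at a tetrasubstituted terminus. The Lewis acids usual for such cyclocondensations (TiCl4, Me3SiOTf) endanger the diene and the silyl ethers. A6 can aromatise to a 4-pyranone by losing its C3 silyloxy group. The chosen plan answers the regiochemical question by the polarity of the siloxyalkyne and pays for it with the late O5 demethylation.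

Key step: step 11

Remark on the chemistry: flavanone numbering (O1, C2–C4, C4a, C5–C8, C8a; ring B primed) is used for ring A and ring C atoms at every stage, also before ring C exists.

Step 1
Reactants: 1 (R)-(−)-carvone
Product: 2 (1R,4R,6R)-1-methyl-4-(prop-1-en-2-yl)-7-oxabicyclo[4.1.0]heptan-2-one
Conditions: H2O2 (30% aq), NaOH (cat.), MeOH, 0 °C
Reagents that add atoms: hydrogen peroxide, OO
Why: Weitz–Scheffer nucleophilic epoxidation: hydroperoxide adds only to the enone and leaves the isolated isopropenyl alkene alone; attack anti to the isopropenyl group gives the trans epoxide, whose two new centres are erased in step 2.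

Step 2
Reactants: 2 (1R,4R,6R)-1-methyl-4-(prop-1-en-2-yl)-7-oxabicyclo[4.1.0]heptan-2-one
Product: 4 (3R)-5-oxo-3-(prop-1-en-2-yl)pentanoic acid, via glycol 3 (not isolated)
Conditions: H5IO6 (2.5 equiv), THF–H2O, 0 °C → rt
Reagents that add atoms: water, O
Why: Periodic acid opens the epoxide hydrolytically to glycol 3 and then cleaves its diol and α-ketol C–C bonds (Malaprade cleavage), so the methyl-bearing carbon leaves as acetic acid, the ketone carbon becomes CO2H and the epoxide CH becomes CHO. The surviving stereocentre is β to both carbonyls and cannot epimerise.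

Step 3
Reactants: 4 (3R)-5-oxo-3-(prop-1-en-2-yl)pentanoic acid
Product: 5 ethyl (3R)-5-oxo-3-(prop-1-en-2-yl)pentanoate
Conditions: EtI, KHCO3, DMF, rt
Reagents that add atoms: iodoethane, CCI
Why: SN2 O-alkylation of the carboxylate under a base too weak to enolise the aldehyde; alkylation also pulls any cyclic lactol form of 4 to the open-chain ester.

Step 4
Reactants: 5 ethyl (3R)-5-oxo-3-(prop-1-en-2-yl)pentanoate
Product: 6 ethyl (3R)-6-methyl-3-(prop-1-en-2-yl)hept-5-enoate
Conditions: i-PrPPh3I, n-BuLi, THF, 0 °C; then 5, −78 → 0 °C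
Reagents that add atoms: isopropyltriphenylphosphonium iodide, CC(C)[P+](c1ccccc1)(c1ccccc1)c1ccccc1.[I-]
Why: Wittig olefination with the non-stabilised isopropylidene ylide, which reacts with the aldehyde far faster than with the ester; the alkene position is fixed by the carbonyl and the symmetrical terminus leaves no E/Z question.

Step 5
Reactants: 6 ethyl (3R)-6-methyl-3-(prop-1-en-2-yl)hept-5-enoate
Product: 9 triisopropyl{[(4R)-7-methyl-4-(prop-1-en-2-yl)oct-6-en-1-yn-1-yl]oxy}silane, via dibromo enolate 7 (not isolated), via lithium ynolate 8 (not isolated)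
Conditions: CH2Br2, lithium 2,2,6,6-tetramethylpiperidide, THF, −78 °C; then 6; LiN(SiMe3)2; n-BuLi, −78 → 0 °C; i-Pr3SiCl, −78 °C → rt
Reagents that add atoms: dibromomethane, BrCBr; chlorotriisopropylsilane, CC(C)[Si](Cl)(C(C)C)C(C)C
Why: Kowalski ester homologation: dibromomethyllithium adds to the ester, enolate 7 undergoes bromine–lithium exchange and the carbenoid rearranges with 1,2-shift of the alkyl group to ynolate 8, which the bulky chlorosilane silylates on oxygen. The migrating carbon is a CH2, so the stereocentre is not involved.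

Step 6
Reactants: 10 2-methylhex-5-en-2-ol
Product: 11 triethyl[(2-methylhex-5-en-2-yl)oxy]silane
Conditions: Et3SiOTf, 2,6-lutidine, CH2Cl2, 0 °C
Reagents that add atoms: triethylsilyl trifluoromethanesulfonate, CC[Si](CC)(CC)OS(=O)(=O)C(F)(F)F
Why: Silyl triflate silylation of a tertiary alcohol; the resulting hindered triethylsilyl ether should survive base, fluoride at 0 °C and heat, and is lost in the acid step 17.

Step 7
Reactants: 11 triethyl[(2-methylhex-5-en-2-yl)oxy]silane
Product: 13 5-methyl-5-(triethylsilyloxy)hexan-1-ol, via alkylborane 12 (not isolated)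
Conditions: 9-BBN, THF, 0 °C → rt; then NaOH, H2O2, 0 °C
Reagents that add atoms: hydrogen peroxide, OO
Why: Brown hydroboration–oxidation; 9-BBN adds to the terminal alkene with anti-Markovnikov selectivity and alkaline peroxide replaces boron by hydroxyl without touching the silyl ether.

Step 8
Reactants: 13 5-methyl-5-(triethylsilyloxy)hexan-1-ol
Product: 15 5-methyl-5-(triethylsilyloxy)hexanoic acid, via aldehyde 14 (not isolated)
Conditions: TEMPO (2,2,6,6-tetramethylpiperidin-1-oxyl, cat.), PhI(OAc)2, MeCN–H2O (pH 7 buffer), rt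
Reagents that add atoms: water, O
Why: Oxoammonium-mediated oxidation of the primary alcohol to aldehyde 14 and, through its hydrate, to the acid; the buffered medium spares the tertiary silyl ether.

Step 9
Reactants: 16 2-chloro-1,1-dimethoxyethane
Product: 18 methoxyacetylene, via sodium methoxyacetylide 17 (not isolated)
Conditions: NaNH2 (3 equiv), liquid NH3, −33 °C; then sat. aq NaCl, −20 °C; distilled into a cold trap and used as an ethereal solution
Reagents that add atoms: none
Why: Twofold base-induced elimination (HCl and methanol) gives acetylide 17, protonated on quench; this is the classical preparation of 1-alkoxyalkynes from chloroacetaldehyde acetals. Methyl is chosen over ethyl because only a methyl ether at O5 can be removed in step 18.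

Step 10
Reactants: 15 5-methyl-5-(triethylsilyloxy)hexanoic acid; 18 methoxyacetylene
Product: 21 3-methoxy-4-[3-methyl-3-(triethylsilyloxy)butyl]cyclobut-2-en-1-one (racemic), via acid chloride 19 (not isolated), via alkylketene 20 (not isolated)
Conditions: 1-chloro-N,N,2-trimethylprop-1-en-1-amine, CH2Cl2, 0 °C → rt; then added slowly to 18 (3 equiv), Et3N, Et2O, 0 °C → rt
Reagents that add atoms: none
Why: Ghosez's reagent forms the acid chloride without HCl, so the silyl ether survives; triethylamine generates ketene 20, which undergoes [2+2] cycloaddition with the ynol ether, whose nucleophilic CH carbon bonds to the ketene carbonyl carbon, giving only the 3-alkoxy-4-alkyl isomer. Slow addition and excess 18 counter ketene dimerisation; the racemic C4 centre becomes sp2 in step 11.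

Step 11
Reactants: 21 3-methoxy-4-[3-methyl-3-(triethylsilyloxy)butyl]cyclobut-2-en-1-one; 9 triisopropyl{[(4R)-7-methyl-4-(prop-1-en-2-yl)oct-6-en-1-yn-1-yl]oxy}silane
Product: 26 3-methoxy-2-[3-methyl-3-(triethylsilyloxy)butyl]-6-[(2R)-5-methyl-2-(prop-1-en-2-yl)hex-4-en-1-yl]-5-(triisopropylsilyloxy)phenol, via vinylketene 22 (not isolated), via alkenylcyclobutenone 23 (not isolated), via dienylketene 24 (not isolated), via cyclohexadienone 25 (not isolated)
Conditions: 21 (1.3 equiv), toluene, 80 °C, then 110 °C, sealed tube, argon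
Reagents that add atoms: none
Why: Danheiser benzannulation, here with a 3-alkoxy-4-alkylcyclobutenone as vinylketene source and a siloxyalkyne as ketenophile, both established partner classes. Thermal conrotatory 4π opening of 21 gives vinylketene 22 with the alkyl group turning outward. The polarised ynol ether 9 then adds to the ketene C=C in a [2+2]: its nucleophilic lavandulyl-bearing carbon bonds to the ketene carbonyl carbon (C7–C8) and its silyloxy carbon to the α-carbon (C4a–C8a), giving 23. A second strain-releasing 4π opening gives dienylketene 24, and ring A closes by a thermally allowed disrotatory 6π electrocyclisation (C6–C7) to dienone 25, which tautomerises irreversibly to phenol 26. No stereocentre is created: the racemic centre of 21 and the sp3 ring carbons of 23 and 25 all end as aromatic carbons, and the lavandulyl centre is not involved under these neutral conditions. The step needs regio- and chemoselectivity: the O-silyl polarisation of 9 places lavandulyl on C8 next to the silyloxy group on C8a, and the 4-alkyl group of 21 ends on C6 beside the new O7 hydroxyl. Ketenes do not attack the isolated 1,5-diene or the silyl ethers, and 110 °C is far below the Cope rearrangement of the diene. The new hydroxyl lies between two alkyl groups, which should keep it from being acylated by 22; the excess of 21 covers ketene lost to dimerisation.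

Step 12
Reactants: 26 3-methoxy-2-[3-methyl-3-(triethylsilyloxy)butyl]-6-[(2R)-5-methyl-2-(prop-1-en-2-yl)hex-4-en-1-yl]-5-(triisopropylsilyloxy)phenol
Product: 28 1-methoxy-3,5-bis(methoxymethoxy)-2-[3-methyl-3-(triethylsilyloxy)butyl]-4-[(2R)-5-methyl-2-(prop-1-en-2-yl)hex-4-en-1-yl]benzene, via resorcinol 27 (not isolated)
Conditions: Bu4NF (1.1 equiv), THF, 0 °C; then NaH, MOMCl, DMF, 0 °C → rt (one pot, argon)
Reagents that add atoms: chloromethyl methyl ether, COCCl
Why: Fluoride cleaves the aryl silyl ether much faster than the hindered tertiary alkyl silyl ether, and the two phenoxides are then alkylated by MOMCl (Williamson etherification) without isolating the air-sensitive resorcinol. O1 now carries a group that directs lithiation, survives basic peroxide and leaves in the ring-closing acid step, while O5 keeps its distinct methyl group.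

Step 13
Reactants: 29 2,4-dihydroxybenzaldehyde
Product: 30 2,4-bis(methoxymethoxy)benzaldehyde
Conditions: MOMCl, i-Pr2NEt, CH2Cl2, 0 °C → reflux
Reagents that add atoms: chloromethyl methyl ether, COCCl
Why: Standard acetal protection of both phenols; the hydrogen-bonded 2-hydroxyl reacts more slowly but completely with excess reagent.

Step 14
Reactants: 30 2,4-bis(methoxymethoxy)benzaldehyde
Product: 31 (2E)-3-[2,4-bis(methoxymethoxy)phenyl]-N-methoxy-N-methylprop-2-enamide
Conditions: (EtO)2P(O)CH2C(O)N(OMe)Me, NaH, THF, 0 °C → rt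
Reagents that add atoms: diethyl {2-[methoxy(methyl)amino]-2-oxoethyl}phosphonate, CCOP(=O)(CC(=O)N(C)OC)OCC
Why: Horner–Wadsworth–Emmons olefination with a stabilised phosphonate anion, which gives the (E)-enamide.

Step 15
Reactants: 28 1-methoxy-3,5-bis(methoxymethoxy)-2-[3-methyl-3-(triethylsilyloxy)butyl]-4-[(2R)-5-methyl-2-(prop-1-en-2-yl)hex-4-en-1-yl]benzene; 31 (2E)-3-[2,4-bis(methoxymethoxy)phenyl]-N-methoxy-N-methylprop-2-enamide
Product: 33 (2E)-3-[2,4-bis(methoxymethoxy)phenyl]-1-{2-methoxy-4,6-bis(methoxymethoxy)-3-[3-methyl-3-(triethylsilyloxy)butyl]-5-[(2R)-5-methyl-2-(prop-1-en-2-yl)hex-4-en-1-yl]phenyl}prop-2-en-1-one, via aryllithium 32 (not isolated)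
Conditions: n-BuLi, THF, 0 °C; then 31, −78 → −20 °C; aq NH4Cl
Reagents that add atoms: none
Why: Directed ortho-metalation: C4a–H is the only ring hydrogen and lies between the methoxy and MOM-oxy groups, so it is removed in preference to benzylic or allylic hydrogens. Aryllithium 32 adds once, in 1,2-fashion, to the Weinreb amide and the chelated adduct releases the (E)-enone on work-up.

Step 16
Reactants: 33 (2E)-3-[2,4-bis(methoxymethoxy)phenyl]-1-{2-methoxy-4,6-bis(methoxymethoxy)-3-[3-methyl-3-(triethylsilyloxy)butyl]-5-[(2R)-5-methyl-2-(prop-1-en-2-yl)hex-4-en-1-yl]phenyl}prop-2-en-1-one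
Product: 34 [(2R,3S)-3-[2,4-bis(methoxymethoxy)phenyl]oxiran-2-yl]{2-methoxy-4,6-bis(methoxymethoxy)-3-[3-methyl-3-(triethylsilyloxy)butyl]-5-[(2R)-5-methyl-2-(prop-1-en-2-yl)hex-4-en-1-yl]phenyl}methanone
Conditions: poly-L-leucine, urea·H2O2, DBU, THF, rt
Reagents that add atoms: urea–hydrogen peroxide, NC(N)=O.OO
Why: Juliá–Colonna epoxidation: the helical polypeptide delivers hydroperoxide to one face of the enone, and the L-polymer gives the (αR,βS) epoxide of chalcones. The nucleophilic oxidant cannot epoxidise the isolated lavandulyl alkenes; the Cα configuration set here becomes C3.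

Step 17
Reactants: 34 [(2R,3S)-3-[2,4-bis(methoxymethoxy)phenyl]oxiran-2-yl]{2-methoxy-4,6-bis(methoxymethoxy)-3-[3-methyl-3-(triethylsilyloxy)butyl]-5-[(2R)-5-methyl-2-(prop-1-en-2-yl)hex-4-en-1-yl]phenyl}methanone
Product: 35 (2R,3R)-2-(2,4-dihydroxyphenyl)-3,7-dihydroxy-6-(3-hydroxy-3-methylbutyl)-5-methoxy-8-[(2R)-5-methyl-2-(prop-1-en-2-yl)hex-4-en-1-yl]-2,3-dihydro-4H-chromen-4-one
Conditions: HCl (1.25 M in MeOH), THF, 0 → 40 °C
Reagents that add atoms: none
Why: Acid opens the epoxide at the benzylic carbon, whose cation is stabilised by the 2,4-dioxygenated ring B, and O1, freed from its carbonyl-flanked MOM ether, closes ring C in 6-endo fashion; this is the established route from 2′-MOM-oxy chalcone epoxides to trans-dihydroflavonols. C3 keeps the Cα configuration because its C–O bond is not broken, and C2 settles trans to it because the O1–C2 bond ionises reversibly. The same medium removes the other MOM ethers and the triethylsilyl ether, while the O5 methyl ether keeps O5 out of the cyclisation.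

Step 18
Reactants: 35 (2R,3R)-2-(2,4-dihydroxyphenyl)-3,7-dihydroxy-6-(3-hydroxy-3-methylbutyl)-5-methoxy-8-[(2R)-5-methyl-2-(prop-1-en-2-yl)hex-4-en-1-yl]-2,3-dihydro-4H-chromen-4-one
Product: 36 (2R,3R)-2-(2,4-dihydroxyphenyl)-3,5,7-trihydroxy-6-(3-hydroxy-3-methylbutyl)-8-[(2R)-5-methyl-2-(prop-1-en-2-yl)hex-4-en-1-yl]-2,3-dihydro-4H-chromen-4-one
Conditions: MgI2·OEt2, THF, 50 °C; aq NH4Cl
Reagents that add atoms: none
Why: Chelation-assisted demethylation: magnesium binds the C4 carbonyl and O5, and iodide removes the methyl group by SN2. The reagent is known to demethylate 5-O-methyl 8-prenylflavanones with free phenols and the prenyl group intact, and no stereocentre takes part.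

Compound list
1 | (R)-(−)-carvone, (5R)-2-methyl-5-(prop-1-en-2-yl)cyclohex-2-en-1-one | CC1=CC[C@H](CC1=O)C(C)=C | starting material
2 | (1R,4R,6R)-1-methyl-4-(prop-1-en-2-yl)-7-oxabicyclo[4.1.0]heptan-2-one | C[C@@]12O[C@@H]1C[C@H](CC2=O)C(C)=C | intermediate
3 | (5R)-2,3-dihydroxy-2-methyl-5-(prop-1-en-2-yl)cyclohexan-1-one (glycol, not isolated; carbinol centres not defined, both are cleaved) | CC1(O)C(O)C[C@H](CC1=O)C(C)=C | intermediate
4 | (3R)-5-oxo-3-(prop-1-en-2-yl)pentanoic acid | O=CC[C@H](CC(=O)O)C(C)=C | intermediate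
5 | ethyl (3R)-5-oxo-3-(prop-1-en-2-yl)pentanoate | O=CC[C@H](CC(=O)OCC)C(C)=C | intermediate
6 | ethyl (3R)-6-methyl-3-(prop-1-en-2-yl)hept-5-enoate (ethyl homolavandulate) | CC(C)=CC[C@H](CC(=O)OCC)C(C)=C | intermediate
7 | lithium (4R)-1,1-dibromo-7-methyl-4-(prop-1-en-2-yl)octa-1,6-dien-2-olate (not isolated) | C=C(C)[C@H](CC=C(C)C)CC(O[Li])=C(Br)Br | intermediate
8 | lithium (4R)-7-methyl-4-(prop-1-en-2-yl)oct-6-en-1-yn-1-olate (not isolated) | C=C(C)[C@H](CC=C(C)C)CC#CO[Li] | intermediate
9 | triisopropyl{[(4R)-7-methyl-4-(prop-1-en-2-yl)oct-6-en-1-yn-1-yl]oxy}silane (lavandulyl siloxyalkyne) | C=C(C)[C@H](CC=C(C)C)CC#CO[Si](C(C)C)(C(C)C)C(C)C | intermediate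
10 | 2-methylhex-5-en-2-ol | CC(C)(O)CCC=C | starting material
11 | triethyl[(2-methylhex-5-en-2-yl)oxy]silane | CC[Si](CC)(CC)OC(C)(C)CCC=C | intermediate
12 | 9-[5-methyl-5-(triethylsilyloxy)hexyl]-9-borabicyclo[3.3.1]nonane (not isolated) | CC[Si](CC)(CC)OC(C)(C)CCCCB1C2CCCC1CCC2 | intermediate
13 | 5-methyl-5-(triethylsilyloxy)hexan-1-ol | CC[Si](CC)(CC)OC(C)(C)CCCCO | intermediate
14 | 5-methyl-5-(triethylsilyloxy)hexanal (not isolated) | CC[Si](CC)(CC)OC(C)(C)CCCC=O | intermediate
15 | 5-methyl-5-(triethylsilyloxy)hexanoic acid | CC[Si](CC)(CC)OC(C)(C)CCCC(=O)O | intermediate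
16 | 2-chloro-1,1-dimethoxyethane | COC(CCl)OC | starting material
17 | sodium methoxyacetylide (not isolated) | COC#C[Na] | intermediate
18 | methoxyacetylene | COC#C | intermediate
19 | 5-methyl-5-(triethylsilyloxy)hexanoyl chloride (not isolated) | CC[Si](CC)(CC)OC(C)(C)CCCC(=O)Cl | intermediate
20 | 5-methyl-5-(triethylsilyloxy)hex-1-en-1-one (alkylketene, not isolated) | CC[Si](CC)(CC)OC(C)(C)CCC=C=O | intermediate
21 | 3-methoxy-4-[3-methyl-3-(triethylsilyloxy)butyl]cyclobut-2-en-1-one (racemic) | COC1=CC(=O)C1CCC(C)(C)O[Si](CC)(CC)CC | intermediate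
22 | (3Z)-3-methoxy-7-methyl-7-(triethylsilyloxy)octa-1,3-dien-1-one (vinylketene, not isolated) | O=C=C/C(OC)=C/CCC(C)(C)O[Si](CC)(CC)CC | intermediate
23 | 4-[(1Z)-1-methoxy-5-methyl-5-(triethylsilyloxy)hex-1-en-1-yl]-2-[(2R)-5-methyl-2-(prop-1-en-2-yl)hex-4-en-1-yl]-3-(triisopropylsilyloxy)cyclobut-2-en-1-one (both configurations at C4, not isolated) | O=C1C(C[C@@H](CC=C(C)C)C(C)=C)=C(O[Si](C(C)C)(C(C)C)C(C)C)C1/C(OC)=C/CCC(C)(C)O[Si](CC)(CC)CC | intermediate
24 | 5-methoxy-9-methyl-2-[(2R)-5-methyl-2-(prop-1-en-2-yl)hex-4-en-1-yl]-9-(triethylsilyloxy)-3-(triisopropylsilyloxy)deca-1,3,5-trien-1-one (dienylketene, not isolated) | O=C=C(C[C@@H](CC=C(C)C)C(C)=C)/C(O[Si](C(C)C)(C(C)C)C(C)C)=C\C(OC)=C\CCC(C)(C)O[Si](CC)(CC)CC | intermediate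
25 | 5-methoxy-6-[3-methyl-3-(triethylsilyloxy)butyl]-2-[(2R)-5-methyl-2-(prop-1-en-2-yl)hex-4-en-1-yl]-3-(triisopropylsilyloxy)cyclohexa-2,4-dien-1-one (both configurations at C6, not isolated) | O=C1C(C[C@@H](CC=C(C)C)C(C)=C)=C(O[Si](C(C)C)(C(C)C)C(C)C)C=C(OC)C1CCC(C)(C)O[Si](CC)(CC)CC | intermediate
26 | 3-methoxy-2-[3-methyl-3-(triethylsilyloxy)butyl]-6-[(2R)-5-methyl-2-(prop-1-en-2-yl)hex-4-en-1-yl]-5-(triisopropylsilyloxy)phenol (ring A) | C=C(C)[C@H](CC=C(C)C)Cc1c(O)c(CCC(C)(C)O[Si](CC)(CC)CC)c(OC)cc1O[Si](C(C)C)(C(C)C)C(C)C | intermediate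
27 | 5-methoxy-4-[3-methyl-3-(triethylsilyloxy)butyl]-2-[(2R)-5-methyl-2-(prop-1-en-2-yl)hex-4-en-1-yl]benzene-1,3-diol (not isolated) | C=C(C)[C@H](CC=C(C)C)Cc1c(O)c(CCC(C)(C)O[Si](CC)(CC)CC)c(OC)cc1O | intermediate
28 | 1-methoxy-3,5-bis(methoxymethoxy)-2-[3-methyl-3-(triethylsilyloxy)butyl]-4-[(2R)-5-methyl-2-(prop-1-en-2-yl)hex-4-en-1-yl]benzene | C=C(C)[C@H](CC=C(C)C)Cc1c(OCOC)c(CCC(C)(C)O[Si](CC)(CC)CC)c(OC)cc1OCOC | intermediate
29 | 2,4-dihydroxybenzaldehyde | O=Cc1ccc(O)cc1O | starting material
30 | 2,4-bis(methoxymethoxy)benzaldehyde | O=Cc1ccc(OCOC)cc1OCOC | intermediate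
31 | (2E)-3-[2,4-bis(methoxymethoxy)phenyl]-N-methoxy-N-methylprop-2-enamide | CON(C)C(=O)/C=C/c1ccc(OCOC)cc1OCOC | intermediate
32 | {2-methoxy-4,6-bis(methoxymethoxy)-3-[3-methyl-3-(triethylsilyloxy)butyl]-5-[(2R)-5-methyl-2-(prop-1-en-2-yl)hex-4-en-1-yl]phenyl}lithium (not isolated) | C=C(C)[C@H](CC=C(C)C)Cc1c(OCOC)c(CCC(C)(C)O[Si](CC)(CC)CC)c(OC)c([Li])c1OCOC | intermediate
33 | (2E)-3-[2,4-bis(methoxymethoxy)phenyl]-1-{2-methoxy-4,6-bis(methoxymethoxy)-3-[3-methyl-3-(triethylsilyloxy)butyl]-5-[(2R)-5-methyl-2-(prop-1-en-2-yl)hex-4-en-1-yl]phenyl}prop-2-en-1-one | C=C(C)[C@H](CC=C(C)C)Cc1c(OCOC)c(CCC(C)(C)O[Si](CC)(CC)CC)c(OC)c(C(=O)/C=C/c2ccc(OCOC)cc2OCOC)c1OCOC | intermediate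
34 | [(2R,3S)-3-[2,4-bis(methoxymethoxy)phenyl]oxiran-2-yl]{2-methoxy-4,6-bis(methoxymethoxy)-3-[3-methyl-3-(triethylsilyloxy)butyl]-5-[(2R)-5-methyl-2-(prop-1-en-2-yl)hex-4-en-1-yl]phenyl}methanone | C=C(C)[C@H](CC=C(C)C)Cc1c(OCOC)c(CCC(C)(C)O[Si](CC)(CC)CC)c(OC)c(C(=O)[C@@H]2O[C@H]2c2ccc(OCOC)cc2OCOC)c1OCOC | intermediate
35 | (2R,3R)-2-(2,4-dihydroxyphenyl)-3,7-dihydroxy-6-(3-hydroxy-3-methylbutyl)-5-methoxy-8-[(2R)-5-methyl-2-(prop-1-en-2-yl)hex-4-en-1-yl]-2,3-dihydro-4H-chromen-4-one | C=C(C)[C@H](CC=C(C)C)Cc1c(O)c(CCC(C)(C)O)c(OC)c2c1O[C@H](c1ccc(O)cc1O)[C@@H](O)C2=O | intermediate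
36 | (2R,3R)-2-(2,4-dihydroxyphenyl)-3,5,7-trihydroxy-6-(3-hydroxy-3-methylbutyl)-8-[(2R)-5-methyl-2-(prop-1-en-2-yl)hex-4-en-1-yl]-2,3-dihydro-4H-chromen-4-one | C=C(C)[C@H](CC=C(C)C)Cc1c(O)c(CCC(C)(C)O)c(O)c2c1O[C@H](c1ccc(O)cc1O)[C@@H](O)C2=O | target

Total step count: 18 (the one-pot desilylation–etherification of step 12 counted as one). Longest linear sequence: 11 steps (steps 1–5, 11, 12, 15–18).

Steps least certain to work

Step 11 (key step). The electrocyclic opening of the vinylogous-ester cyclobutenone may be slow compared with dimerisation of the vinylketene or thermal loss of the ynol ether, leaving low conversion to ring A. The fallback generates vinylketene 22 at or below room temperature by 1,4-dehydrochlorination instead of ring opening. It sets out from acid 15 and uses 9. Activation with carbonyldiimidazole and reaction with Mg(O2CCH2CO2Me)2 (Masamune homologation) gives methyl 7-methyl-3-oxo-7-(triethylsilyloxy)octanoate F1. Trimethyl orthoformate in methanol with catalytic pyridinium p-toluenesulfonate gives methyl (2E)-3-methoxy-7-methyl-7-(triethylsilyloxy)oct-2-enoate F2. LiOH in aqueous THF gives (2E)-3-methoxy-7-methyl-7-(triethylsilyloxy)oct-2-enoic acid F3, and Ghosez's reagent gives (2E)-3-methoxy-7-methyl-7-(triethylsilyloxy)oct-2-enoyl chloride F4. Triethylamine in the presence of 9 removes the γ-hydrogen of F4 to give 22, which is trapped as 23; warming to 80 °C completes the cascade and the route is rejoined at 26.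

Step 2. Hydrolytic opening of the carbonyl-deactivated epoxide may be slow, and the acid may hydrate or shift the isopropenyl double bond before cleavage is complete. The fallback sets out from 1 and masks the isopropenyl group so that the enone can be cleaved by ozone. Br2 (1 equiv, CH2Cl2, −78 °C) adds to the electron-rich 1,1-disubstituted alkene to give (5R)-5-(1,2-dibromopropan-2-yl)-2-methylcyclohex-2-en-1-one F5. Ozonolysis (O3, CH2Cl2–MeOH, −78 °C; Me2S) followed by H5IO6, which cleaves the resulting 1,2-diketone, gives (3R)-3-(1,2-dibromopropan-2-yl)-5-oxopentanoic acid F6. Zn dust in acetic acid–ether restores the alkene, and the route is rejoined at 4.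

Step 16. Facial selectivity may be poor, because the fully substituted aryl ketone of 33 is twisted out of conjugation and lies at the edge of the substrate range of the polypeptide catalyst. The minor epoxide would end as the (2S,3S) flavanonol, which differs from 36 only at centres remote from the lavandulyl one and would be hard to remove. The fallback sets the epoxide on ring B before the coupling and sets out from 31. Shi epoxidation is run with KHSO5 (as 2KHSO5·KHSO4·K2SO4), K2CO3 buffer and 1,2:4,5-di-O-isopropylidene-β-L-erythro-2,3-hexodiulo-2,6-pyranose in MeCN–dimethoxymethane–water at 0 °C. This L-series ketone is the enantiomer of the usual fructose-derived catalyst, and the spiro transition-state model predicts the (2R,3S) epoxide from it. The product is (2R,3S)-3-[2,4-bis(methoxymethoxy)phenyl]-N-methoxy-N-methyloxirane-2-carboxamide F7, whose optical purity can be raised by recrystallisation. Aryllithium 32, made from 28 as in step 15, then adds to the Weinreb carbonyl of F7 at −78 °C, and the route is rejoined at 34.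

Step 17. During the time needed to remove the MOM ethers that are not next to the carbonyl, the freed phenols may capture a protonated lavandulyl alkene or the tertiary carbocation (chroman formation), and the opened epoxide may undergo 1,2-aroyl shift. The fallback separates ring closure from deprotection and sets out from 34. Catalytic pyridinium p-toluenesulfonate in CH2Cl2–MeOH at 0 °C opens the epoxide; the O1 MOM ether oxygen captures the benzylic cation and sheds its methoxymethyl group. This gives (2R,3R)-2-[2,4-bis(methoxymethoxy)phenyl]-3-hydroxy-5-methoxy-7-(methoxymethoxy)-6-[3-methyl-3-(triethylsilyloxy)butyl]-8-[(2R)-5-methyl-2-(prop-1-en-2-yl)hex-4-en-1-yl]-2,3-dihydro-4H-chromen-4-one F8. Me3SiOTf with 2,2′-bipyridyl, then water, removes the aryl MOM ethers without protic acid and gives (2R,3R)-2-(2,4-dihydroxyphenyl)-3,7-dihydroxy-5-methoxy-6-[3-methyl-3-(triethylsilyloxy)butyl]-8-[(2R)-5-methyl-2-(prop-1-en-2-yl)hex-4-en-1-yl]-2,3-dihydro-4H-chromen-4-one F9. Pyridine-buffered HF·pyridine in THF at 0 °C frees the tertiary alcohol, and the route is rejoined at 35.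

Step 18. Demethylation may be incomplete at temperatures the flavanonol tolerates, or the heated Lewis acid may open ring C through the ring B quinone methide and epimerise C2 and C3 while the 2′- and 4′-phenols are free. The fallback blocks that pathway by masking the phenols first and sets out from 35. t-BuMe2SiCl and imidazole in DMF at 0 °C give the 7,2′,4′-tris(tert-butyldimethylsilyl) ether of 35 F10. MgI2·OEt2 in THF then cleaves the O5 methyl ether on a substrate that cannot form the quinone methide, giving the 7,2′,4′-tris(tert-butyldimethylsilyl) ether of 36 F11. Pyridine-buffered HF·pyridine removes the silyl groups, and the route is rejoined at 36.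

Further compounds
F1 | step 11 | methyl 7-methyl-3-oxo-7-(triethylsilyloxy)octanoate | COC(=O)CC(=O)CCCC(C)(C)O[Si](CC)(CC)CC
F2 | step 11 | methyl (2E)-3-methoxy-7-methyl-7-(triethylsilyloxy)oct-2-enoate | COC(=O)/C=C(\CCCC(C)(C)O[Si](CC)(CC)CC)OC
F3 | step 11 | (2E)-3-methoxy-7-methyl-7-(triethylsilyloxy)oct-2-enoic acid | OC(=O)/C=C(\CCCC(C)(C)O[Si](CC)(CC)CC)OC
F4 | step 11 | (2E)-3-methoxy-7-methyl-7-(triethylsilyloxy)oct-2-enoyl chloride | ClC(=O)/C=C(\CCCC(C)(C)O[Si](CC)(CC)CC)OC
F5 | step 2 | (5R)-5-(1,2-dibromopropan-2-yl)-2-methylcyclohex-2-en-1-one (both configurations at the brominated carbon) | CC1=CC[C@H](CC1=O)C(C)(Br)CBr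
F6 | step 2 | (3R)-3-(1,2-dibromopropan-2-yl)-5-oxopentanoic acid (both configurations at the brominated carbon) | O=CC[C@H](CC(=O)O)C(C)(Br)CBr
F7 | step 16 | (2R,3S)-3-[2,4-bis(methoxymethoxy)phenyl]-N-methoxy-N-methyloxirane-2-carboxamide | CON(C)C(=O)[C@@H]1O[C@H]1c1ccc(OCOC)cc1OCOC
F8 | step 17 | (2R,3R)-2-[2,4-bis(methoxymethoxy)phenyl]-3-hydroxy-5-methoxy-7-(methoxymethoxy)-6-[3-methyl-3-(triethylsilyloxy)butyl]-8-[(2R)-5-methyl-2-(prop-1-en-2-yl)hex-4-en-1-yl]-2,3-dihydro-4H-chromen-4-one | C=C(C)[C@H](CC=C(C)C)Cc1c(OCOC)c(CCC(C)(C)O[Si](CC)(CC)CC)c(OC)c2c1O[C@H](c1ccc(OCOC)cc1OCOC)[C@@H](O)C2=O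
F9 | step 17 | (2R,3R)-2-(2,4-dihydroxyphenyl)-3,7-dihydroxy-5-methoxy-6-[3-methyl-3-(triethylsilyloxy)butyl]-8-[(2R)-5-methyl-2-(prop-1-en-2-yl)hex-4-en-1-yl]-2,3-dihydro-4H-chromen-4-one | C=C(C)[C@H](CC=C(C)C)Cc1c(O)c(CCC(C)(C)O[Si](CC)(CC)CC)c(OC)c2c1O[C@H](c1ccc(O)cc1O)[C@@H](O)C2=O
F10 | step 18 | (2R,3R)-2-[2,4-bis(tert-butyldimethylsilyloxy)phenyl]-7-(tert-butyldimethylsilyloxy)-3-hydroxy-6-(3-hydroxy-3-methylbutyl)-5-methoxy-8-[(2R)-5-methyl-2-(prop-1-en-2-yl)hex-4-en-1-yl]-2,3-dihydro-4H-chromen-4-one | C=C(C)[C@H](CC=C(C)C)Cc1c(O[Si](C)(C)C(C)(C)C)c(CCC(C)(C)O)c(OC)c2c1O[C@H](c1ccc(O[Si](C)(C)C(C)(C)C)cc1O[Si](C)(C)C(C)(C)C)[C@@H](O)C2=O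
F11 | step 18 | (2R,3R)-2-[2,4-bis(tert-butyldimethylsilyloxy)phenyl]-7-(tert-butyldimethylsilyloxy)-3,5-dihydroxy-6-(3-hydroxy-3-methylbutyl)-8-[(2R)-5-methyl-2-(prop-1-en-2-yl)hex-4-en-1-yl]-2,3-dihydro-4H-chromen-4-one | C=C(C)[C@H](CC=C(C)C)Cc1c(O[Si](C)(C)C(C)(C)C)c(CCC(C)(C)O)c(O)c2c1O[C@H](c1ccc(O[Si](C)(C)C(C)(C)C)cc1O[Si](C)(C)C(C)(C)C)[C@@H](O)C2=O
A1 | alternative 1 | (2R,3R)-3-[2,4-bis(methoxymethoxy)phenyl]-3-{2-bromo-3,5-bis(methoxymethoxy)-4-[3-methyl-3-(triethylsilyloxy)butyl]-6-[(2R)-5-methyl-2-(prop-1-en-2-yl)hex-4-en-1-yl]phenoxy}-2-(tert-butyldimethylsilyloxy)-N-methoxy-N-methylpropanamide | C=C(C)[C@H](CC=C(C)C)Cc1c(OCOC)c(CCC(C)(C)O[Si](CC)(CC)CC)c(OCOC)c(Br)c1O[C@H](c1ccc(OCOC)cc1OCOC)[C@@H](O[Si](C)(C)C(C)(C)C)C(=O)N(C)OC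
A2 | alternative 1 | fully protected trans-flavanonol, (2R,3R)-2-[2,4-bis(methoxymethoxy)phenyl]-3-(tert-butyldimethylsilyloxy)-5,7-bis(methoxymethoxy)-6-[3-methyl-3-(triethylsilyloxy)butyl]-8-[(2R)-5-methyl-2-(prop-1-en-2-yl)hex-4-en-1-yl]-2,3-dihydro-4H-chromen-4-one | C=C(C)[C@H](CC=C(C)C)Cc1c(OCOC)c(CCC(C)(C)O[Si](CC)(CC)CC)c(OCOC)c2c1O[C@H](c1ccc(OCOC)cc1OCOC)[C@@H](O[Si](C)(C)C(C)(C)C)C2=O
A3 | alternative 2 | 2-(hydroxymethyl)-3,5-bis(methoxymethoxy)-4-[3-methyl-3-(triethylsilyloxy)butyl]-6-[(2R)-5-methyl-2-(prop-1-en-2-yl)hex-4-en-1-yl]phenol | C=C(C)[C@H](CC=C(C)C)Cc1c(OCOC)c(CCC(C)(C)O[Si](CC)(CC)CC)c(OCOC)c(CO)c1O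
A4 | alternative 2 | (E)-2-[2,4-bis(methoxymethoxy)phenyl]ethenyl 2,2-dimethylpropanoate | CC(C)(C)C(=O)O/C=C/c1ccc(OCOC)cc1OCOC
A5 | alternative 2 | (2R,3S)-2-[2,4-bis(methoxymethoxy)phenyl]-5,7-bis(methoxymethoxy)-6-[3-methyl-3-(triethylsilyloxy)butyl]-8-[(2R)-5-methyl-2-(prop-1-en-2-yl)hex-4-en-1-yl]-3,4-dihydro-2H-chromen-3-yl 2,2-dimethylpropanoate | C=C(C)[C@H](CC=C(C)C)Cc1c(OCOC)c(CCC(C)(C)O[Si](CC)(CC)CC)c(OCOC)c2c1O[C@H](c1ccc(OCOC)cc1OCOC)[C@@H](OC(=O)C(C)(C)C)C2
A6 | alternative 3 | (2R,3R)-5-bromo-2-[2,4-bis(methoxymethoxy)phenyl]-3-(tert-butyldimethylsilyloxy)-2,3-dihydro-4H-pyran-4-one | BrC1=CO[C@H](c2ccc(OCOC)cc2OCOC)[C@@H](O[Si](C)(C)C(C)(C)C)C1=O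
A7 | alternative 3 | 1-methoxy-1,3-bis(trimethylsilyloxy)buta-1,3-diene carrying the 3-methyl-3-(triethylsilyloxy)butyl chain on C2 and the lavandulyl group on C4 (alkene geometries not defined) | C=C(C)[C@H](CC=C(C)C)CC=C(O[Si](C)(C)C)C(CCC(C)(C)O[Si](CC)(CC)CC)=C(OC)O[Si](C)(C)C
A8 | alternative 3 | (2R,3R)-2-[2,4-bis(methoxymethoxy)phenyl]-3-(tert-butyldimethylsilyloxy)-5,7-dihydroxy-6-[3-methyl-3-(triethylsilyloxy)butyl]-8-[(2R)-5-methyl-2-(prop-1-en-2-yl)hex-4-en-1-yl]-2,3-dihydro-4H-chromen-4-one | C=C(C)[C@H](CC=C(C)C)Cc1c(O)c(CCC(C)(C)O[Si](CC)(CC)CC)c(O)c2c1O[C@H](c1ccc(OCOC)cc1OCOC)[C@@H](O[Si](C)(C)C(C)(C)C)C2=O
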